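**Retrosynthetic overview**
1. Target ⇐ one fluoride deprotection ⇐ two Stille couplings: C17–C18 (lactone vinylstannane, fragment A) and C11–C12 (E/Z-diiodide, fragment B) onto a C1–C11 keto vinylstannane (fragment C).
2. Fragment A: chiral phosphoric acid-catalysed anti-crotylboration of a stannyl enal, acrylate formation, ring-closing metathesis.
3. Fragment B: C15 by organocatalytic transfer hydrogenation; Takai and α-iodo-Wittig olefinations give the E- and Z-vinyl iodides.
4. Fragment C: C8–C9 by a chiral phosphoric acid-catalysed allenylboration (key step, new), then C8 oxidation; C5 by anti-selective hydroboration/B-alkyl Suzuki coupling; C6/C7 by a Lewis base-catalysed anti-aldol of methacrolein.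
5. Ring order: the dihydropyranone is the only ring; it is closed first in fragment A (step 4) and carried unchanged through the last coupling.

Assumption: the SMILES is read as (2E,5R,6R,7R,9S,10E,12E,15R,16Z,18E) with a trans-(2R,3S) lactone, and compounds 1, 3, 6, 9, 10, 13, 16, 21, 22, 26, 30 and 33 (all achiral) and the catalysts are taken as purchasable.

**Fragment A (lactone stannane)**

Step 1
Reactants: 1 (2E)-3-(tributylstannyl)prop-2-en-1-ol
Product: 2 (2E)-3-(tributylstannyl)prop-2-enal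
Conditions: MnO2 (15 equiv), CH2Cl2, rt
Reagents that add atoms: none
Why: Allylic oxidation with MnO2 stops at the enal and leaves the vinylstannane and its E geometry untouched.

Step 2
Reactants: 2 (2E)-3-(tributylstannyl)prop-2-enal; 3 (E)-crotylboronic acid pinacol ester
Product: 5 (1E,3S,4S)-4-methyl-1-(tributylstannyl)hexa-1,5-dien-3-ol, via O-pinacolboryl adduct 4 (not isolated)
Conditions: (S)-TRIP (5 mol%), 4 Å MS, PhMe, −30 °C; then H2O
Reagents that add atoms: none
Why: Chiral phosphoric acid-catalysed crotylboration through a closed chair transition state, in which the E-crotyl unit gives the anti pair and the catalyst directs attack to the Si face of the enal, so both lactone stereocentres are set by asymmetric catalysis.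

Step 3
Reactants: 5 (1E,3S,4S)-4-methyl-1-(tributylstannyl)hexa-1,5-dien-3-ol; 6 acryloyl chloride
Product: 7 (1E,3S,4S)-4-methyl-1-(tributylstannyl)hexa-1,5-dien-3-yl prop-2-enoate
Conditions: iPr2NEt, DMAP (cat.), CH2Cl2, 0 °C
Reagents that add atoms: none
Why: DMAP-catalysed O-acylation of the secondary alcohol does not touch either stereocentre.

Step 4
Reactants: 7 (1E,3S,4S)-4-methyl-1-(tributylstannyl)hexa-1,5-dien-3-yl prop-2-enoate
Product: 8 (5S,6S)-5-methyl-6-[(E)-2-(tributylstannyl)ethenyl]-5,6-dihydro-2H-pyran-2-one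
Conditions: second-generation Grubbs catalyst RuCl2(=CHPh)(PCy3)(H2IMes) (5 mol%), CH2Cl2 (5 mM), 40 °C
Reagents that add atoms: none
Why: Ring-closing metathesis of the acrylate with the terminal vinyl group closes the six-membered unsaturated lactone (trans, from the anti alcohol), while the bulky 1,2-disubstituted stannylalkene is a spectator.

**Fragment B (diiodide)**

Step 5
Reactants: 9 1,1-dimethoxypropan-2-one; 10 (formylmethylene)triphenylphosphorane
Product: 11 (2E)-4,4-dimethoxy-3-methylbut-2-enal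
Conditions: PhMe, 90 °C
Reagents that add atoms: none
Why: Wittig olefination of the activated ketone with the stabilised formyl ylide gives mainly the E-enal, and any Z isomer is acceptable because step 6 is stereoconvergent.

Step 6
Reactants: 11 (2E)-4,4-dimethoxy-3-methylbut-2-enal
Product: 12 (3R)-4,4-dimethoxy-3-methylbutanal
Conditions: (S)-2-tert-butyl-3-methylimidazolidin-4-one·CCl3CO2H (20 mol%), Hantzsch ester (1.2 equiv), CHCl3, −30 °C
Reagents that add atoms: none
Why: Iminium-catalysed organocatalytic transfer hydrogenation, in which E/Z iminium ions equilibrate and hydride is delivered to one face of the β-carbon, sets C15 as R by asymmetric catalysis.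

Step 7
Reactants: 12 (3R)-4,4-dimethoxy-3-methylbutanal; 13 iodoform
Product: 14 (1E,4R)-1-iodo-5,5-dimethoxy-4-methylpent-1-ene
Conditions: CrCl2 (6 equiv), THF/1,4-dioxane (1:6), 0 °C → rt
Reagents that add atoms: none
Why: Takai olefination converts the aldehyde into the E-vinyl iodide and tolerates the acetal and the β-stereocentre.

Step 8
Reactants: 14 (1E,4R)-1-iodo-5,5-dimethoxy-4-methylpent-1-ene
Product: 15 (2R,4E)-5-iodo-2-methylpent-4-enal
Conditions: TsOH·H2O (10 mol%), acetone/H2O (10:1), 0 °C → rt; used crude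
Reagents that add atoms: water, O
Why: Mild acid-catalysed acetal hydrolysis releases the α-methyl aldehyde, which is used at once so that it does not epimerise.

Step 9
Reactants: 15 (2R,4E)-5-iodo-2-methylpent-4-enal; 16 triphenyl(propyl)phosphonium iodide
Product: 20 (1E,4R,5Z)-1,6-diiodo-4-methylocta-1,5-diene, via propylidene ylide 17 (not isolated), via iodophosphonium iodide 18 (not isolated), via iodo ylide 19 (not isolated)
Conditions: 16, n-BuLi, THF, 0 °C; I2, −78 °C; NaN(SiMe3)2, −20 °C; then 15, −78 °C → rt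
Reagents that add atoms: iodine, II
Why: Stork–Zhao-type α-iodo-Wittig olefination gives the Z-trisubstituted vinyl iodide (iodine cis to the chain) under kinetic control at low temperature without epimerising C15.

**Allenylboronate 25 and enol triflate 29**

Step 10
Reactants: 21 [(tert-butyldimethylsilyl)oxy]acetaldehyde; 22 prop-1-yn-1-ylmagnesium bromide
Product: 24 1-[(tert-butyldimethylsilyl)oxy]pent-3-yn-2-yl methyl carbonate (racemic), via magnesium alkoxide 23 (not isolated)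
Conditions: THF, −78 → 0 °C; then ClCO2Me, 0 °C → rt
Reagents that add atoms: methyl chloroformate, COC(=O)Cl
Why: Grignard 1,2-addition followed by in situ O-acylation of the alkoxide gives the propargylic carbonate in one pot.

Step 11
Reactants: 24 1-[(tert-butyldimethylsilyl)oxy]pent-3-yn-2-yl methyl carbonate (racemic)
Product: 25 tert-butyldimethyl{[4-(4,4,5,5-tetramethyl-1,3,2-dioxaborolan-2-yl)penta-2,3-dien-1-yl]oxy}silane (racemic allene)
Conditions: CuCl (10 mol%), KOtBu (10 mol%), Xantphos (10 mol%), B2pin2 (1.2 equiv), THF, rt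
Reagents that add atoms: bis(pinacolato)diboron, CC1(C)OB(OC1(C)C)B1OC(C)(C)C(C)(C)O1
Why: Copper-catalysed SN2′ borylation of a propargylic carbonate places boron on the methyl-bearing alkyne carbon and gives the trisubstituted allenylboronate.

Step 12
Reactants: 26 2,2,6-trimethyl-4H-1,3-dioxin-4-one
Product: 28 2-(trimethylsilyl)ethyl 3-oxobutanoate, via acetylketene 27 (not isolated)
Conditions: Me3SiCH2CH2OH (1.0 equiv), PhMe, 110 °C (acetone distilled off)
Reagents that add atoms: 2-(trimethylsilyl)ethanol, C[Si](C)(C)CCO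
Why: Thermal retro-[4+2] cleavage of the dioxinone gives acetylketene, which is trapped by the alcohol (acetoacetylation).

Step 13
Reactants: 28 2-(trimethylsilyl)ethyl 3-oxobutanoate
Product: 29 2-(trimethylsilyl)ethyl (2E)-3-{[(trifluoromethyl)sulfonyl]oxy}but-2-enoate
Conditions: Tf2O, aq. Me4NOH, hexanes, 5 °C → rt
Reagents that add atoms: trifluoromethanesulfonic anhydride, O=S(=O)(OS(=O)(=O)C(F)(F)F)C(F)(F)F
Why: O-triflation of the non-chelated tetramethylammonium enolate gives the E-enol triflate (triflate trans to the ester).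

**Fragment C and endgame**

Step 14
Reactants: 30 tert-butyl propanoate
Product: 32 tert-butyl{[(1E)-1-tert-butoxyprop-1-en-1-yl]oxy}dimethylsilane, via lithium enolate 31 (not isolated)
Conditions: LiN(iPr)2, THF, −78 °C; then TBSCl, DMPU, −78 °C → rt
Reagents that add atoms: tert-butyldimethylsilyl chloride, CC(C)(C)[Si](C)(C)Cl
Why: Kinetic ester enolisation and O-silylation give the silyl ketene acetal, whose geometry does not matter for the anti-aldol of step 15.

Step 15
Reactants: 32 tert-butyl{[(1E)-1-tert-butoxyprop-1-en-1-yl]oxy}dimethylsilane; 33 methacrolein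
Product: 35 tert-butyl (2R,3S)-3-hydroxy-2,4-dimethylpent-4-enoate, via trichlorosilyl ether 34 (not isolated)
Conditions: SiCl4 (1.1 equiv), binaphthyldiamine-derived chiral bisphosphoramide (5 mol%, enantiomer giving Si-face attack), iPr2NEt (10 mol%), CH2Cl2, −78 °C; then H2O
Reagents that add atoms: none
Why: Lewis base-catalysed (phosphoramide-activated SiCl4) Mukaiyama-type aldol through an open transition state is anti-selective for propanoate ketene acetals with enals and the catalyst fixes the aldehyde face, so C6 and C7 are the first stereocentres of this branch and come from asymmetric catalysis.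

Step 16
Reactants: 35 tert-butyl (2R,3S)-3-hydroxy-2,4-dimethylpent-4-enoate
Product: 36 tert-butyl (2R,3S)-2,4-dimethyl-3-[(triethylsilyl)oxy]pent-4-enoate
Conditions: TESCl, imidazole, DMF, 0 °C → rt
Reagents that add atoms: chlorotriethylsilane, CC[Si](CC)(CC)Cl
Why: Silylation protects the C6 hydroxyl for the later C8 oxidation.

Step 17
Reactants: 36 tert-butyl (2R,3S)-2,4-dimethyl-3-[(triethylsilyl)oxy]pent-4-enoate
Product: 38 (2R,3S)-2,4-dimethyl-3-[(triethylsilyl)oxy]pent-4-enal, via aluminium hemiacetal 37 (not isolated)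
Conditions: iBu2AlH (1.2 equiv), CH2Cl2, −78 °C; then aq. potassium sodium tartrate
Reagents that add atoms: none
Why: Partial ester reduction stops at the tetrahedral aluminium hemiacetal at −78 °C and releases the aldehyde on work-up without epimerising C7.

Step 18
Reactants: 38 (2R,3S)-2,4-dimethyl-3-[(triethylsilyl)oxy]pent-4-enal; 25 racemic allenylboronate (2.5 equiv)
Product: 40 (3S,4S,5R,6S)-6-{[(tert-butyldimethylsilyl)oxy]methyl}-2,4-dimethyl-3-[(triethylsilyl)oxy]non-1-en-7-yn-5-ol, via O-pinacolboryl adduct 39 (not isolated)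
Conditions: (R)-TRIP (10 mol%), 4 Å MS, PhMe, −20 → 0 °C; then H2O
Reagents that add atoms: none
Why: Proposed new method: chiral phosphoric acid-catalysed kinetic-resolution allenylboration of an enantioenriched α-methyl-β-silyloxy aldehyde with a racemic α,γ-disubstituted allenyl pinacolboronate, in which the acid hydrogen-bonds to a boronate oxygen and the formyl C–H and so organises the closed six-membered SE2′ transition state for Re-face attack on 38 (also its Felkin and 1,3-anti face), only the allene enantiomer that keeps its CH2OTBS group away from the aldehyde chain reacts fast, and the C8–C9 bond therefore forms anti with C9 fixed as in the target (C8 is oxidised later); the closest known reaction type is the Brønsted acid-catalysed propargylation and crotylboration of aldehydes with allenyl and crotyl pinacolboronates, including kinetic resolution of racemic γ-methyl allenylboronates, which has not been shown for α-methyl-γ-(silyloxymethyl) allenylboronates or with a resolving chiral aldehyde.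

Step 19
Reactants: 40 (3S,4S,5R,6S)-6-{[(tert-butyldimethylsilyl)oxy]methyl}-2,4-dimethyl-3-[(triethylsilyl)oxy]non-1-en-7-yn-5-ol; 29 2-(trimethylsilyl)ethyl (2E)-3-{[(trifluoromethyl)sulfonyl]oxy}but-2-enoate
Product: 42 2-(trimethylsilyl)ethyl (2E,5R,6R,7S,8R,9S)-9-{[(tert-butyldimethylsilyl)oxy]methyl}-8-hydroxy-3,5,7-trimethyl-6-[(triethylsilyl)oxy]dodec-2-en-10-ynoate, via alkyl-9-BBN borane 41 (not isolated)
Conditions: 9-BBN (2.5 equiv), THF, 0 °C → rt; then 29, Pd(dppf)Cl2 (5 mol%), AsPh3 (10 mol%), Cs2CO3, DMF/H2O, rt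
Reagents that add atoms: none
Why: Hydroboration of the 1,1-disubstituted alkene next to the silyloxy stereocentre is anti-selective (allylic strain control) and sets C5, the hindered internal alkyne reacts far more slowly, and the B-alkyl Suzuki–Miyaura coupling with the E-enol triflate keeps the alkene geometry.

Step 20
Reactants: 42 2-(trimethylsilyl)ethyl (2E,5R,6R,7S,8R,9S)-9-{[(tert-butyldimethylsilyl)oxy]methyl}-8-hydroxy-3,5,7-trimethyl-6-[(triethylsilyl)oxy]dodec-2-en-10-ynoate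
Product: 43 2-(trimethylsilyl)ethyl (2E,5R,6R,7S,8R,9S,10E)-9-{[(tert-butyldimethylsilyl)oxy]methyl}-8-hydroxy-3,5,7-trimethyl-11-(tributylstannyl)-6-[(triethylsilyl)oxy]dodeca-2,10-dienoate
Conditions: Bu3SnH (1.3 equiv), PdCl2(PPh3)2 (3 mol%), THF, 0 °C
Reagents that add atoms: tributyltin hydride, CCCC[SnH](CCCC)CCCC
Why: Palladium-catalysed syn-hydrostannation puts tin on the less hindered methyl-bearing alkyne carbon and gives the E-vinylstannane.

Step 21
Reactants: 43 2-(trimethylsilyl)ethyl (2E,5R,6R,7S,8R,9S,10E)-9-{[(tert-butyldimethylsilyl)oxy]methyl}-8-hydroxy-3,5,7-trimethyl-11-(tributylstannyl)-6-[(triethylsilyl)oxy]dodeca-2,10-dienoate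
Product: 44 2-(trimethylsilyl)ethyl (2E,5R,6R,7R,9S,10E)-9-{[(tert-butyldimethylsilyl)oxy]methyl}-3,5,7-trimethyl-8-oxo-11-(tributylstannyl)-6-[(triethylsilyl)oxy]dodeca-2,10-dienoate
Conditions: Dess–Martin periodinane, NaHCO3, CH2Cl2, 0 °C → rt
Reagents that add atoms: none
Why: Dess–Martin oxidation of the only free hydroxyl gives the C8 ketone under buffered, non-basic conditions that do not epimerise C7 or C9.

Step 22
Reactants: 44 2-(trimethylsilyl)ethyl (2E,5R,6R,7R,9S,10E)-9-{[(tert-butyldimethylsilyl)oxy]methyl}-3,5,7-trimethyl-8-oxo-11-(tributylstannyl)-6-[(triethylsilyl)oxy]dodeca-2,10-dienoate; 20 (1E,4R,5Z)-1,6-diiodo-4-methylocta-1,5-diene (1.3 equiv)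
Product: 45 2-(trimethylsilyl)ethyl (2E,5R,6R,7R,9S,10E,12E,15R,16Z)-9-{[(tert-butyldimethylsilyl)oxy]methyl}-17-iodo-3,5,7,11,15-pentamethyl-8-oxo-6-[(triethylsilyl)oxy]nonadeca-2,10,12,16-tetraenoate
Conditions: Pd2(dba)3 (5 mol%), AsPh3 (40 mol%), CuI (10 mol%), NMP, rt
Reagents that add atoms: none
Why: Stille coupling under neutral conditions, in which oxidative addition is much faster at the unhindered E-1,2-disubstituted iodide than at the trisubstituted α-ethyl iodide, forms C11–C12 with retention of both alkene geometries.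

Step 23
Reactants: 45 2-(trimethylsilyl)ethyl (2E,5R,6R,7R,9S,10E,12E,15R,16Z)-9-{[(tert-butyldimethylsilyl)oxy]methyl}-17-iodo-3,5,7,11,15-pentamethyl-8-oxo-6-[(triethylsilyl)oxy]nonadeca-2,10,12,16-tetraenoate; 8 (5S,6S)-5-methyl-6-[(E)-2-(tributylstannyl)ethenyl]-5,6-dihydro-2H-pyran-2-one (1.5 equiv)
Product: 46 2-(trimethylsilyl)ethyl (2E,5R,6R,7R,9S,10E,12E,15R,16Z,18E)-9-{[(tert-butyldimethylsilyl)oxy]methyl}-17-ethyl-3,5,7,11,15-pentamethyl-19-[(2R,3S)-3-methyl-6-oxo-3,6-dihydro-2H-pyran-2-yl]-8-oxo-6-[(triethylsilyl)oxy]nonadeca-2,10,12,16,18-pentaenoate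
Conditions: Pd2(dba)3 (5 mol%), AsPh3 (40 mol%), CuI (10 mol%), NMP, 35 °C
Reagents that add atoms: none
Why: A second Stille coupling joins the remaining Z-iodide to the unhindered E-alkenylstannane with retention, giving the 16Z,18E-diene without base that could harm the lactone or C9.

Step 24
Reactants: 46 2-(trimethylsilyl)ethyl (2E,5R,6R,7R,9S,10E,12E,15R,16Z,18E)-9-{[(tert-butyldimethylsilyl)oxy]methyl}-17-ethyl-3,5,7,11,15-pentamethyl-19-[(2R,3S)-3-methyl-6-oxo-3,6-dihydro-2H-pyran-2-yl]-8-oxo-6-[(triethylsilyl)oxy]nonadeca-2,10,12,16,18-pentaenoate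
Product: 47 (2E,5R,6R,7R,9S,10E,12E,15R,16Z,18E)-17-ethyl-6-hydroxy-9-(hydroxymethyl)-3,5,7,11,15-pentamethyl-19-[(2R,3S)-3-methyl-6-oxo-3,6-dihydro-2H-pyran-2-yl]-8-oxononadeca-2,10,12,16,18-pentaenoic acid
Conditions: TASF (6 equiv), wet DMF, 0 °C → rt; then pH 7 phosphate buffer
Reagents that add atoms: none
Why: Fluoride-mediated global desilylation cleaves the TES and TBS ethers and fragments the 2-(trimethylsilyl)ethyl ester (β-elimination to ethene) in one operation, giving the target.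

**Compound list**
1 | (2E)-3-(tributylstannyl)prop-2-en-1-ol | CCCC[Sn](CCCC)(CCCC)/C=C/CO | starting material
2 | (2E)-3-(tributylstannyl)prop-2-enal | CCCC[Sn](CCCC)(CCCC)/C=C/C=O | intermediate
3 | (E)-crotylboronic acid pinacol ester | C/C=C/CB1OC(C)(C)C(C)(C)O1 | starting material
4 | O-pinacolboryl ether of 5 | CCCC[Sn](CCCC)(CCCC)/C=C/[C@@H](OB1OC(C)(C)C(C)(C)O1)[C@@H](C)C=C | intermediate
5 | (1E,3S,4S)-4-methyl-1-(tributylstannyl)hexa-1,5-dien-3-ol | CCCC[Sn](CCCC)(CCCC)/C=C/[C@@H](O)[C@@H](C)C=C | intermediate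
6 | acryloyl chloride | C=CC(=O)Cl | starting material
7 | (1E,3S,4S)-4-methyl-1-(tributylstannyl)hexa-1,5-dien-3-yl prop-2-enoate | CCCC[Sn](CCCC)(CCCC)/C=C/[C@@H](OC(=O)C=C)[C@@H](C)C=C | intermediate
8 | (5S,6S)-5-methyl-6-[(E)-2-(tributylstannyl)ethenyl]-5,6-dihydro-2H-pyran-2-one | CCCC[Sn](CCCC)(CCCC)/C=C/[C@H]1OC(=O)C=C[C@@H]1C | intermediate
9 | 1,1-dimethoxypropan-2-one | CC(=O)C(OC)OC | starting material
10 | (formylmethylene)triphenylphosphorane | O=CC=P(c1ccccc1)(c1ccccc1)c1ccccc1 | starting material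
11 | (2E)-4,4-dimethoxy-3-methylbut-2-enal | COC(OC)/C(C)=C/C=O | intermediate
12 | (3R)-4,4-dimethoxy-3-methylbutanal | O=CC[C@@H](C)C(OC)OC | intermediate
13 | iodoform | IC(I)I | starting material
14 | (1E,4R)-1-iodo-5,5-dimethoxy-4-methylpent-1-ene | I/C=C/C[C@@H](C)C(OC)OC | intermediate
15 | (2R,4E)-5-iodo-2-methylpent-4-enal | I/C=C/C[C@@H](C)C=O | intermediate
16 | triphenyl(propyl)phosphonium iodide | CCC[P+](c1ccccc1)(c1ccccc1)c1ccccc1.[I-] | starting material
17 | triphenyl(propylidene)phosphorane | CCC=P(c1ccccc1)(c1ccccc1)c1ccccc1 | intermediate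
18 | (1-iodopropyl)triphenylphosphonium iodide | CCC(I)[P+](c1ccccc1)(c1ccccc1)c1ccccc1.[I-] | intermediate
19 | (1-iodopropylidene)triphenylphosphorane | CCC(I)=P(c1ccccc1)(c1ccccc1)c1ccccc1 | intermediate
20 | (1E,4R,5Z)-1,6-diiodo-4-methylocta-1,5-diene | I/C=C/C[C@@H](C)/C=C(\I)CC | intermediate
21 | [(tert-butyldimethylsilyl)oxy]acetaldehyde | O=CCO[Si](C)(C)C(C)(C)C | starting material
22 | prop-1-yn-1-ylmagnesium bromide | CC#C[Mg]Br | starting material
23 | bromomagnesium 1-[(tert-butyldimethylsilyl)oxy]pent-3-yn-2-olate (racemic) | CC#CC(CO[Si](C)(C)C(C)(C)C)O[Mg]Br | intermediate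
24 | 1-[(tert-butyldimethylsilyl)oxy]pent-3-yn-2-yl methyl carbonate (racemic) | CC#CC(CO[Si](C)(C)C(C)(C)C)OC(=O)OC | intermediate
25 | tert-butyldimethyl{[4-(4,4,5,5-tetramethyl-1,3,2-dioxaborolan-2-yl)penta-2,3-dien-1-yl]oxy}silane (racemic allene) | CC(=C=CCO[Si](C)(C)C(C)(C)C)B1OC(C)(C)C(C)(C)O1 | intermediate
26 | 2,2,6-trimethyl-4H-1,3-dioxin-4-one | CC1=CC(=O)OC(C)(C)O1 | starting material
27 | acetylketene | CC(=O)C=C=O | intermediate
28 | 2-(trimethylsilyl)ethyl 3-oxobutanoate | CC(=O)CC(=O)OCC[Si](C)(C)C | intermediate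
29 | 2-(trimethylsilyl)ethyl (2E)-3-{[(trifluoromethyl)sulfonyl]oxy}but-2-enoate | C/C(OS(=O)(=O)C(F)(F)F)=C\C(=O)OCC[Si](C)(C)C | intermediate
30 | tert-butyl propanoate | CCC(=O)OC(C)(C)C | starting material
31 | lithium enolate of 30 (methyl cis to tert-butoxy) | C/C=C(\OC(C)(C)C)O[Li] | intermediate
32 | tert-butyl{[(1E)-1-tert-butoxyprop-1-en-1-yl]oxy}dimethylsilane | C/C=C(\OC(C)(C)C)O[Si](C)(C)C(C)(C)C | intermediate
33 | methacrolein | CC(=C)C=O | starting material
34 | tert-butyl (2R,3S)-2,4-dimethyl-3-[(trichlorosilyl)oxy]pent-4-enoate | CC(=C)[C@@H](O[Si](Cl)(Cl)Cl)[C@@H](C)C(=O)OC(C)(C)C | intermediate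
35 | tert-butyl (2R,3S)-3-hydroxy-2,4-dimethylpent-4-enoate | CC(=C)[C@@H](O)[C@@H](C)C(=O)OC(C)(C)C | intermediate
36 | tert-butyl (2R,3S)-2,4-dimethyl-3-[(triethylsilyl)oxy]pent-4-enoate | CC(=C)[C@@H](O[Si](CC)(CC)CC)[C@@H](C)C(=O)OC(C)(C)C | intermediate
37 | diisobutylaluminium tert-butyl hemiacetal of 38 | CC(=C)[C@@H](O[Si](CC)(CC)CC)[C@@H](C)C(OC(C)(C)C)O[Al](CC(C)C)CC(C)C | intermediate
38 | (2R,3S)-2,4-dimethyl-3-[(triethylsilyl)oxy]pent-4-enal | CC(=C)[C@@H](O[Si](CC)(CC)CC)[C@@H](C)C=O | intermediate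
39 | O-pinacolboryl ether of 40 | CC#C[C@@H](CO[Si](C)(C)C(C)(C)C)[C@@H](OB1OC(C)(C)C(C)(C)O1)[C@H](C)[C@H](O[Si](CC)(CC)CC)C(C)=C | intermediate
40 | (3S,4S,5R,6S)-6-{[(tert-butyldimethylsilyl)oxy]methyl}-2,4-dimethyl-3-[(triethylsilyl)oxy]non-1-en-7-yn-5-ol | CC#C[C@@H](CO[Si](C)(C)C(C)(C)C)[C@@H](O)[C@H](C)[C@H](O[Si](CC)(CC)CC)C(C)=C | intermediate
41 | (2R,3R,4S,5R,6S)-1-(9-borabicyclo[3.3.1]nonan-9-yl)-6-{[(tert-butyldimethylsilyl)oxy]methyl}-2,4-dimethyl-3-[(triethylsilyl)oxy]non-7-yn-5-ol | CC#C[C@@H](CO[Si](C)(C)C(C)(C)C)[C@@H](O)[C@H](C)[C@H](O[Si](CC)(CC)CC)[C@H](C)CB1C2CCCC1CCC2 | intermediate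
42 | 2-(trimethylsilyl)ethyl (2E,5R,6R,7S,8R,9S)-9-{[(tert-butyldimethylsilyl)oxy]methyl}-8-hydroxy-3,5,7-trimethyl-6-[(triethylsilyl)oxy]dodec-2-en-10-ynoate | CC#C[C@@H](CO[Si](C)(C)C(C)(C)C)[C@@H](O)[C@H](C)[C@H](O[Si](CC)(CC)CC)[C@H](C)C/C(C)=C/C(=O)OCC[Si](C)(C)C | intermediate
43 | 2-(trimethylsilyl)ethyl (2E,5R,6R,7S,8R,9S,10E)-9-{[(tert-butyldimethylsilyl)oxy]methyl}-8-hydroxy-3,5,7-trimethyl-11-(tributylstannyl)-6-[(triethylsilyl)oxy]dodeca-2,10-dienoate | C/C([Sn](CCCC)(CCCC)CCCC)=C\[C@@H](CO[Si](C)(C)C(C)(C)C)[C@@H](O)[C@H](C)[C@H](O[Si](CC)(CC)CC)[C@H](C)C/C(C)=C/C(=O)OCC[Si](C)(C)C | intermediate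
44 | 2-(trimethylsilyl)ethyl (2E,5R,6R,7R,9S,10E)-9-{[(tert-butyldimethylsilyl)oxy]methyl}-3,5,7-trimethyl-8-oxo-11-(tributylstannyl)-6-[(triethylsilyl)oxy]dodeca-2,10-dienoate | C/C([Sn](CCCC)(CCCC)CCCC)=C\[C@@H](CO[Si](C)(C)C(C)(C)C)C(=O)[C@H](C)[C@H](O[Si](CC)(CC)CC)[C@H](C)C/C(C)=C/C(=O)OCC[Si](C)(C)C | intermediate
45 | 2-(trimethylsilyl)ethyl (2E,5R,6R,7R,9S,10E,12E,15R,16Z)-9-{[(tert-butyldimethylsilyl)oxy]methyl}-17-iodo-3,5,7,11,15-pentamethyl-8-oxo-6-[(triethylsilyl)oxy]nonadeca-2,10,12,16-tetraenoate | CCC(=C/[C@H](C)C/C=C/C(C)=C/[C@@H](CO[Si](C)(C)C(C)(C)C)C(=O)[C@H](C)[C@H](O[Si](CC)(CC)CC)[C@H](C)C/C(C)=C/C(=O)OCC[Si](C)(C)C)/I | intermediate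
46 | 2-(trimethylsilyl)ethyl (2E,5R,6R,7R,9S,10E,12E,15R,16Z,18E)-9-{[(tert-butyldimethylsilyl)oxy]methyl}-17-ethyl-3,5,7,11,15-pentamethyl-19-[(2R,3S)-3-methyl-6-oxo-3,6-dihydro-2H-pyran-2-yl]-8-oxo-6-[(triethylsilyl)oxy]nonadeca-2,10,12,16,18-pentaenoate | CCC(=C/[C@H](C)C/C=C/C(C)=C/[C@@H](CO[Si](C)(C)C(C)(C)C)C(=O)[C@H](C)[C@H](O[Si](CC)(CC)CC)[C@H](C)C/C(C)=C/C(=O)OCC[Si](C)(C)C)/C=C/[C@H]1OC(=O)C=C[C@@H]1C | intermediate
47 | (2E,5R,6R,7R,9S,10E,12E,15R,16Z,18E)-17-ethyl-6-hydroxy-9-(hydroxymethyl)-3,5,7,11,15-pentamethyl-19-[(2R,3S)-3-methyl-6-oxo-3,6-dihydro-2H-pyran-2-yl]-8-oxononadeca-2,10,12,16,18-pentaenoic acid | CCC(=C/[C@H](C)C/C=C/C(C)=C/[C@@H](CO)C(=O)[C@H](C)[C@H](O)[C@H](C)C/C(C)=C/C(=O)O)/C=C/[C@H]1OC(=O)C=C[C@@H]1C | target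

**Step count and risks**

Total step count: 24. Longest linear sequence: 11 steps (steps 14–24, from 30).

Three steps most likely to fail:

Step 18 (the proposed new allenylboration). The α-methyl group on the boron-bearing carbon may slow the reaction or erode the anti/kinetic-resolution selectivity. The fallback is the known propargylic mesylate/allenylzinc addition (Marshall propargylation); it sets out from 21, 22 and 38 and comes back at 40. Compounds 21 and 22 are combined as in step 10, but alkoxide 23 is quenched with aqueous NH4Cl to give racemic 1-[(tert-butyldimethylsilyl)oxy]pent-3-yn-2-ol F1. MnO2 oxidation gives 1-[(tert-butyldimethylsilyl)oxy]pent-3-yn-2-one F2. Oxazaborolidine reduction ((S)-Me-CBS, catecholborane, −78 °C; the alkynyl group acts as the small group) gives (2R)-1-[(tert-butyldimethylsilyl)oxy]pent-3-yn-2-ol F3, and MsCl/Et3N gives the (2R)-methanesulfonate F4. With Pd(OAc)2 (5 mol%), PPh3 and Et2Zn in THF at −20 °C, F4 is converted by anti-SN2′ palladation and transmetalation into ethyl{(aR)-5-[(tert-butyldimethylsilyl)oxy]penta-2,3-dien-2-yl}zinc F5. F5 adds to 38 through a cyclic SE2′ transition state (anti, Felkin-matched) to give 40.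

Step 22 (mono-coupling of diiodide 20). If the two vinyl iodides are not differentiated well enough, they are introduced one after the other; this fallback sets out from 43 and 14 and comes back at 45. Stille coupling of stannane 43 with mono-iodide 14 (Pd2(dba)3, AsPh3, CuI, NMP) gives 2-(trimethylsilyl)ethyl (2E,5R,6R,7S,8R,9S,10E,12E,15R)-9-{[(tert-butyldimethylsilyl)oxy]methyl}-8-hydroxy-16,16-dimethoxy-3,5,7,11,15-pentamethyl-6-[(triethylsilyl)oxy]hexadeca-2,10,12-trienoate F6. Mild acetal hydrolysis (PPTS, wet acetone) gives the corresponding 16-oxo aldehyde F7. The α-iodo-Wittig reaction of step 9 with ylide 19 (used in excess, since the C8 hydroxyl consumes one equivalent) gives the 17-iodo-(16Z)-nonadeca-2,10,12,16-tetraenoate alcohol F8; at this stage C8 is still an alcohol, so no enolisable ketone meets the ylide. Dess–Martin oxidation of F8 then gives 45.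

Step 24 (global fluoride deprotection). Basic fluoride may cause retro-aldol cleavage, C9 epimerisation or lactone damage in 46. The fallback removes the silicon groups in two stages before the lactone is attached; it sets out from 45 and 8 and comes back at 47. HF·pyridine/pyridine in THF removes the TES and TBS ethers from 45 under acidic conditions to give 2-(trimethylsilyl)ethyl (2E,5R,6R,7R,9S,10E,12E,15R,16Z)-6-hydroxy-9-(hydroxymethyl)-17-iodo-3,5,7,11,15-pentamethyl-8-oxononadeca-2,10,12,16-tetraenoate F9. Water-buffered TASF at 0 °C then only has to fragment the ester of a compound that carries no lactone and forms no alkoxide, giving (2E,5R,6R,7R,9S,10E,12E,15R,16Z)-6-hydroxy-9-(hydroxymethyl)-17-iodo-3,5,7,11,15-pentamethyl-8-oxononadeca-2,10,12,16-tetraenoic acid F10. The final Stille coupling of F10 with 8 (Pd2(dba)3, AsPh3, CuI, NMP), which tolerates free hydroxyl and carboxyl groups, gives 47.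

**Further compounds**
F1 | step 18 | 1-[(tert-butyldimethylsilyl)oxy]pent-3-yn-2-ol (racemic) | CC#CC(O)CO[Si](C)(C)C(C)(C)C
F2 | step 18 | 1-[(tert-butyldimethylsilyl)oxy]pent-3-yn-2-one | CC#CC(=O)CO[Si](C)(C)C(C)(C)C
F3 | step 18 | (2R)-1-[(tert-butyldimethylsilyl)oxy]pent-3-yn-2-ol | CC#C[C@H](CO[Si](C)(C)C(C)(C)C)O
F4 | step 18 | (2R)-1-[(tert-butyldimethylsilyl)oxy]pent-3-yn-2-yl methanesulfonate | CC#C[C@H](CO[Si](C)(C)C(C)(C)C)OS(C)(=O)=O
F5 | step 18 | ethyl{(aR)-5-[(tert-butyldimethylsilyl)oxy]penta-2,3-dien-2-yl}zinc | CC[Zn]C(C)=[C@]=C([H])CO[Si](C)(C)C(C)(C)C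
F6 | step 22 | 2-(trimethylsilyl)ethyl (2E,5R,6R,7S,8R,9S,10E,12E,15R)-9-{[(tert-butyldimethylsilyl)oxy]methyl}-8-hydroxy-16,16-dimethoxy-3,5,7,11,15-pentamethyl-6-[(triethylsilyl)oxy]hexadeca-2,10,12-trienoate | COC(OC)[C@H](C)C/C=C/C(C)=C/[C@@H](CO[Si](C)(C)C(C)(C)C)[C@@H](O)[C@H](C)[C@H](O[Si](CC)(CC)CC)[C@H](C)C/C(C)=C/C(=O)OCC[Si](C)(C)C
F7 | step 22 | 2-(trimethylsilyl)ethyl (2E,5R,6R,7S,8R,9S,10E,12E,15R)-9-{[(tert-butyldimethylsilyl)oxy]methyl}-8-hydroxy-3,5,7,11,15-pentamethyl-16-oxo-6-[(triethylsilyl)oxy]hexadeca-2,10,12-trienoate | O=C[C@H](C)C/C=C/C(C)=C/[C@@H](CO[Si](C)(C)C(C)(C)C)[C@@H](O)[C@H](C)[C@H](O[Si](CC)(CC)CC)[C@H](C)C/C(C)=C/C(=O)OCC[Si](C)(C)C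
F8 | step 22 | 2-(trimethylsilyl)ethyl (2E,5R,6R,7S,8R,9S,10E,12E,15R,16Z)-9-{[(tert-butyldimethylsilyl)oxy]methyl}-8-hydroxy-17-iodo-3,5,7,11,15-pentamethyl-6-[(triethylsilyl)oxy]nonadeca-2,10,12,16-tetraenoate | CCC(=C/[C@H](C)C/C=C/C(C)=C/[C@@H](CO[Si](C)(C)C(C)(C)C)[C@@H](O)[C@H](C)[C@H](O[Si](CC)(CC)CC)[C@H](C)C/C(C)=C/C(=O)OCC[Si](C)(C)C)/I
F9 | step 24 | 2-(trimethylsilyl)ethyl (2E,5R,6R,7R,9S,10E,12E,15R,16Z)-6-hydroxy-9-(hydroxymethyl)-17-iodo-3,5,7,11,15-pentamethyl-8-oxononadeca-2,10,12,16-tetraenoate | CCC(=C/[C@H](C)C/C=C/C(C)=C/[C@@H](CO)C(=O)[C@H](C)[C@H](O)[C@H](C)C/C(C)=C/C(=O)OCC[Si](C)(C)C)/I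
F10 | step 24 | (2E,5R,6R,7R,9S,10E,12E,15R,16Z)-6-hydroxy-9-(hydroxymethyl)-17-iodo-3,5,7,11,15-pentamethyl-8-oxononadeca-2,10,12,16-tetraenoic acid | CCC(=C/[C@H](C)C/C=C/C(C)=C/[C@@H](CO)C(=O)[C@H](C)[C@H](O)[C@H](C)C/C(C)=C/C(=O)O)/I
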